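## Retrosynthetic overview

1. C40 skeleton: two Wittig olefinations (C11=C12 and C11'=C12') join a C15 triol-end phosphonium salt, the commercial C10 trienedial and a C15 furanoid-end phosphonium salt.
2. Both C15 units come from one adduct of a C9 α-hydroxy ketone and a lithiated C6 enynol ether, used as a polarity-reversed (d5, vinylogous homoenolate-type) donor that forms C6–C7 (key step). Titanium bound to the 5-alkoxide delivers the alkynyl group syn and gives the 5,6-trans-diol that both halves need.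
3. Triol end: alkyne to (E)-alkene. Furanoid end: O5 silylated, O6 carbonate, anti-SN2' hydride from palladium (allene with H-8 on the O5 face), then gold 5-endo cyclisation, which turns the allene axis into C8'.
4. The α-hydroxy ketone comes from ketoisophorone: asymmetric transfer hydrogenation (C3), Luche reduction, hydroxyl-directed epoxidation (C5), hydride opening, re-oxidation.
5. Rings: both carbocycles are taken ready-made from ketoisophorone; the only ring built is the 2,5-dihydrofuran, closed before the chain is assembled.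

Assumption: ketoisophorone, (E)-3-methylpent-2-en-4-yn-1-ol and (2E,4E,6E)-2,7-dimethylocta-2,4,6-trienedial are bought; ring and chain positions are cited with carotenoid locants (C1–C6, C7 …; primes for the furanoid half).

## Route

Step 1
Reactants: 1 ketoisophorone (2,6,6-trimethylcyclohex-2-ene-1,4-dione)
Product: 2 (4S)-4-hydroxy-2,6,6-trimethylcyclohex-2-en-1-one [(S)-phorenol]
Conditions: RuCl[(S,S)-TsDPEN](p-cymene) (0.5 mol%), HCO2H/Et3N (5:2), CH2Cl2, 25 °C
Reagents that add atoms: none
Why: Noyori–Ikariya asymmetric transfer hydrogenation reduces only the unhindered C4 carbonyl (the other is flanked by CMe2 and C(Me)=), and the (S,S)-ligand, by analogy with aryl and alkenyl alkyl ketones, gives the (4S)-alcohol that becomes C3 and C3' of the target.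

Step 2
Reactants: 2 (S)-phorenol
Product: 3 (4S)-4-(tert-butyldimethylsilyloxy)-2,6,6-trimethylcyclohex-2-en-1-one
Conditions: TBSCl, imidazole, DMF, 25 °C
Reagents that add atoms: tert-butyldimethylsilyl chloride, CC(C)(C)[Si](C)(C)Cl
Why: Standard silylation of the secondary allylic alcohol; the bulky ether fixes the ring conformation (OTBS pseudo-equatorial) used for stereocontrol in steps 3 and 8.

Step 3
Reactants: 3 silyl enone
Product: 4 (1S,4S)-4-(tert-butyldimethylsilyloxy)-2,6,6-trimethylcyclohex-2-en-1-ol (1-OH trans to 4-OTBS)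
Conditions: NaBH4, CeCl3·7H2O, MeOH, −78 °C
Reagents that add atoms: none
Why: Luche 1,2-reduction; in the envelope conformer with OTBS pseudo-equatorial the neighbouring gem-dimethyl carbon carries a pseudo-axial methyl on one carbonyl face, so hydride enters from the other face and the new hydroxyl ends trans to OTBS.

Step 4
Reactants: 4 allylic alcohol
Product: 5 epoxy alcohol (4,5-epoxide cis to the C6 hydroxyl and trans to OTBS)
Conditions: VO(acac)2 (2 mol%), t-BuOOH, CH2Cl2, 0 °C
Reagents that add atoms: tert-butyl hydroperoxide, CC(C)(C)OO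
Why: Sharpless–Michaelson hydroxyl-directed vanadium epoxidation delivers oxygen syn to the allylic OH, which places the C5 oxygen trans to the C3 silyloxy group (sets C5, 5R in the target).

Step 5
Reactants: 5 epoxy alcohol
Product: 6 (1S,2R,4S)-4-(tert-butyldimethylsilyloxy)-2,6,6-trimethylcyclohexane-1,2-diol (cis-diol)
Conditions: LiAlH4, THF, 0 → 40 °C
Reagents that add atoms: none
Why: Hydride opens the trisubstituted epoxide by SN2 attack at the secondary carbon C4 (trans-diaxial, Fürst–Plattner), leaving the tertiary C5–OH with its configuration untouched.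

Step 6
Reactants: 6 cis-diol
Product: 7 (2R,4S)-4-(tert-butyldimethylsilyloxy)-2-hydroxy-2,6,6-trimethylcyclohexan-1-one (3-OTBS and 5-OH trans)
Conditions: (n-Pr4N)RuO4 (5 mol%), N-methylmorpholine N-oxide, 4 Å MS, CH2Cl2, 25 °C
Reagents that add atoms: none
Why: Ley–Griffith oxidation converts the secondary alcohol to the ketone while the tertiary alcohol cannot react; the product has no α-hydrogen, so it cannot epimerise or enolise.

Step 7
Reactants: 8 (E)-3-methylpent-2-en-4-yn-1-ol
Product: 9 (E)-3-methyl-5-(trimethylsilyloxy)pent-3-en-1-yne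
Conditions: Me3SiCl, Et3N, CH2Cl2, 0 °C
Reagents that add atoms: chlorotrimethylsilane, C[Si](C)(C)Cl
Why: Simple O-silylation; the labile TMS ether masks the primary alcohol during metallation and is removed later without a separate step.

Step 8
Reactants: 7 α-hydroxy ketone; 9 silyl enynol ether
Product: 12 (1S,2R,4S)-4-(tert-butyldimethylsilyloxy)-2,6,6-trimethyl-1-[(E)-3-methyl-5-(trimethylsilyloxy)pent-3-en-1-ynyl]cyclohexane-1,2-diol (trans-diol; alkynyl cis to 5-OH), via lithium acetylide 10 (not isolated), via titanium acetylide 11 (not isolated)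
Conditions: 9 (2.2 equiv), n-BuLi (2.1 equiv), THF, −78 °C; ClTi(OiPr)3 (2.2 equiv), −78 → −30 °C; then 7, −30 → 25 °C; aq. NH4Cl
Reagents that add atoms: none
Why: Proposed new method: this is the key step, in which the C6 acetylide acts as a polarity-reversed (d5, vinylogous homoenolate-type) donor whose C7, an acceptor position counted from the C11 oxygen, is joined to the electrophilic ketone carbon C6; ligand exchange puts titanium on the free axial 5-OH and the alkynyl group is handed over inside that complex to the carbonyl face syn to O5 (alkynyl up, 6-OH down, 5,6-trans-diol), while unbound alkynyltitanium is too unreactive to attack this tetra-α-substituted ketone from the open anti face; closest known reaction: Reetz chelation-controlled RTi(OiPr)3 addition to α-hydroxy ketones.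

Step 9
Reactants: 12 trans-diol enyne
Product: 13 (1R,2R,4S)-4-(tert-butyldimethylsilyloxy)-1-[(1E,3E)-5-hydroxy-3-methylpenta-1,3-dienyl]-2,6,6-trimethylcyclohexane-1,2-diol
Conditions: NaAlH2(OCH2CH2OMe)2, THF, 0 → 25 °C; aq. NaOH, KNaC4H4O6
Reagents that add atoms: none
Why: Trans-hydroalumination of the propargylic alkoxide gives the (7E)-alkene exclusively, and the basic work-up hydrolyses the primary O-SiMe3 group.

Step 10
Reactants: 13 triol dienol
Product: 15 [(2E,4E)-5-[(1R,2R,4S)-4-(tert-butyldimethylsilyloxy)-1,2-dihydroxy-2,6,6-trimethylcyclohexyl]-3-methylpenta-2,4-dienyl]triphenylphosphonium bromide, via allyl bromide 14 (not isolated)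
Conditions: CBr4 (1.05 equiv), PPh3 (2.5 equiv), CH2Cl2, −20 → 25 °C
Reagents that add atoms: carbon tetrabromide, BrC(Br)(Br)Br; triphenylphosphine, c1ccc(cc1)P(c1ccccc1)c1ccccc1
Why: Appel bromination is selective for the primary allylic alcohol at −20 °C (both tertiary alcohols are inert, no acid is formed), and the excess phosphine quaternises the allyl bromide in the same flask.

Step 11
Reactants: 15 triol-end phosphonium salt; 16 (2E,4E,6E)-2,7-dimethylocta-2,4,6-trienedial
Product: 17 (2E,4E,6E,8E,10E,12E)-13-[(1R,2R,4S)-4-(tert-butyldimethylsilyloxy)-1,2-dihydroxy-2,6,6-trimethylcyclohexyl]-2,7,11-trimethyltrideca-2,4,6,8,10,12-hexaenal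
Conditions: 16 (3 equiv), NaOMe, MeOH/CH2Cl2, 0 → 25 °C; then EtOAc, reflux (Z → E)
Reagents that add atoms: none
Why: Wittig olefination with the ylide formed in the presence of excess symmetrical dial gives mono-olefination (C11=C12), and the usual thermal isomerisation of carotenoid Wittig products converts the 11Z portion to all-E.

Step 12
Reactants: 12 trans-diol enyne
Product: 18 (1S,2R,4S)-4-(tert-butyldimethylsilyloxy)-2,6,6-trimethyl-1-[(E)-3-methyl-5-(trimethylsilyloxy)pent-3-en-1-ynyl]-2-(trimethylsilyloxy)cyclohexan-1-ol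
Conditions: Me3SiCl (1.2 equiv), imidazole, DMF, 0 → 25 °C
Reagents that add atoms: chlorotrimethylsilane, C[Si](C)(C)Cl
Why: Kinetic O-silylation picks the 5-OH (one CH2 neighbour) over the 6-OH, which sits between two quaternary carbons; capping O5 leaves O6 as the only oxygen that can be acylated in step 13.

Step 13
Reactants: 18 mono-protected diol
Product: 20 methyl [(1S,2R,4S)-4-(tert-butyldimethylsilyloxy)-2,6,6-trimethyl-1-[(E)-3-methyl-5-(trimethylsilyloxy)pent-3-en-1-ynyl]-2-(trimethylsilyloxy)cyclohexyl] carbonate, via lithium alkoxide 19 (not isolated)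
Conditions: n-BuLi (1.05 equiv), THF, −78 °C; ClCO2Me, −78 → 0 °C
Reagents that add atoms: methyl chloroformate, COC(=O)Cl
Why: Acylation of the lithium alkoxide of the tertiary propargylic alcohol with a small chloroformate; O5–Si and O6 are trans-diaxial (180° apart), so the alkoxide cannot reach silicon and no 1,4-silyl migration occurs.

Step 14
Reactants: 20 propargylic carbonate
Product: 22 (2E)-5-[(2R,4S)-4-(tert-butyldimethylsilyloxy)-2-hydroxy-2,6,6-trimethylcyclohexylidene]-3-methylpenta-2,4-dien-1-ol with R allene axis (H-8 on the side of the 5-OH; C9 on the side of the 5-methyl group), via bis-silyl allene 21 (not isolated)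
Conditions: Pd2(dba)3·CHCl3 (2.5 mol%), PBu3 (10 mol%), HCO2NH4, THF, 25 °C; then K2CO3, MeOH, 25 °C
Reagents that add atoms: none
Why: Tsuji–Mandai hydrogenolysis of a propargylic carbonate: zerovalent palladium attacks C8 anti to the axial C6–O bond, formate supplies hydride and reductive elimination puts H-8 where palladium was (overall anti-SN2'), so the C6 carbinol configuration becomes one allene axis with H-8 on the O5 face; methanolysis then removes both Me3Si ethers and leaves the TBS ether.

Step 15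
Reactants: 22 α-hydroxy vinylallene
Product: 23 (2E)-3-[(2S,6S,7aR)-6-(tert-butyldimethylsilyloxy)-4,4,7a-trimethyl-2,4,5,6,7,7a-hexahydro-1-benzofuran-2-yl]but-2-en-1-ol
Conditions: AuCl3 (5 mol%), THF, 20 °C, dark
Reagents that add atoms: none
Why: Krause-type gold-catalysed 5-endo cycloisomerisation of an α-hydroxyallene: O5 attacks C8 anti to gold and protodeauration leaves the C6'=C7' double bond, so the allene axis is transferred to the C8' centre with C9' on the face of the 5'-methyl group and H-8' on the face of C4' (8'S); the primary alcohol cannot reach the allene across the (E)-alkene.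

Step 16
Reactants: 23 furanoid alcohol
Product: 25 [(2E)-3-[(2S,6S,7aR)-6-(tert-butyldimethylsilyloxy)-4,4,7a-trimethyl-2,4,5,6,7,7a-hexahydro-1-benzofuran-2-yl]but-2-enyl]triphenylphosphonium bromide, via allyl bromide 24 (not isolated)
Conditions: CBr4 (1.05 equiv), PPh3 (2.5 equiv), CH2Cl2, −20 → 25 °C
Reagents that add atoms: carbon tetrabromide, BrC(Br)(Br)Br; triphenylphosphine, c1ccc(cc1)P(c1ccccc1)c1ccccc1
Why: Appel bromination and in situ quaternisation under non-acidic conditions, so the acid-labile allylic ether at C8' is not ionised and C8' is not scrambled.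

Step 17
Reactants: 25 furanoid-end phosphonium salt; 17 C25 aldehyde
Product: 26 3,3'-bis-O-(tert-butyldimethylsilyl) ether of the target (all-E; 3S,5R,6R,3'S,5'R,8'S)
Conditions: NaOMe, MeOH/CH2Cl2, 0 → 25 °C (base added last); then EtOAc, reflux (Z → E)
Reagents that add atoms: none
Why: Wittig olefination forms C11'=C12'; the ylide is generated in the presence of the aldehyde so that it is trapped before it can open the dihydrofuran by vinylogous β-elimination, and thermal isomerisation gives the all-E polyene.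

Step 18
Reactants: 26 bis-silyl ether
Product: 27 (3S,5R,6R,3'S,5'R,8'S)-5',8'-epoxy-5,6,5',8'-tetrahydro-β,β-carotene-3,5,6,3'-tetrol (the target CNP0210286.3)
Conditions: Bu4NF, THF, 25 °C
Reagents that add atoms: none
Why: Fluoride cleaves both secondary silyl ethers under non-acidic conditions, which leaves the tertiary allylic alcohol and the furanoid ether (both acid-sensitive) intact.

## Compound list

1 | ketoisophorone (2,6,6-trimethylcyclohex-2-ene-1,4-dione) | CC1=CC(=O)CC(C)(C)C1=O | starting material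
2 | (4S)-4-hydroxy-2,6,6-trimethylcyclohex-2-en-1-one | O=C1C(C)(C)C[C@H](O)C=C1C | intermediate
3 | (4S)-4-(tert-butyldimethylsilyloxy)-2,6,6-trimethylcyclohex-2-en-1-one | O=C1C(C)(C)C[C@H](O[Si](C)(C)C(C)(C)C)C=C1C | intermediate
4 | (1S,4S)-4-(tert-butyldimethylsilyloxy)-2,6,6-trimethylcyclohex-2-en-1-ol (OH trans to OTBS) | O[C@H]1C(C)(C)C[C@H](O[Si](C)(C)C(C)(C)C)C=C1C | intermediate
5 | epoxy alcohol: 5-(tert-butyldimethylsilyloxy)-1,3,3-trimethyl-7-oxabicyclo[4.1.0]heptan-2-ol, epoxide cis to OH and trans to OTBS | O[C@H]1C(C)(C)C[C@H](O[Si](C)(C)C(C)(C)C)[C@H]2O[C@@]12C | intermediate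
6 | (1S,2R,4S)-4-(tert-butyldimethylsilyloxy)-2,6,6-trimethylcyclohexane-1,2-diol (cis-diol) | O[C@H]1C(C)(C)C[C@H](O[Si](C)(C)C(C)(C)C)C[C@@]1(C)O | intermediate
7 | (2R,4S)-4-(tert-butyldimethylsilyloxy)-2-hydroxy-2,6,6-trimethylcyclohexan-1-one | O=C1C(C)(C)C[C@H](O[Si](C)(C)C(C)(C)C)C[C@@]1(C)O | intermediate
8 | (E)-3-methylpent-2-en-4-yn-1-ol | C#C/C(C)=C/CO | starting material
9 | (E)-3-methyl-5-(trimethylsilyloxy)pent-3-en-1-yne | C#C/C(C)=C/CO[Si](C)(C)C | intermediate
10 | lithium acetylide of 9 | [Li]C#C/C(C)=C/CO[Si](C)(C)C | intermediate (not isolated)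
11 | triisopropoxytitanium acetylide of 9 | CC(C)O[Ti](OC(C)C)(OC(C)C)C#C/C(C)=C/CO[Si](C)(C)C | intermediate (not isolated)
12 | (1S,2R,4S)-4-(tert-butyldimethylsilyloxy)-2,6,6-trimethyl-1-[(E)-3-methyl-5-(trimethylsilyloxy)pent-3-en-1-ynyl]cyclohexane-1,2-diol (trans-diol) | C[Si](C)(C)OC/C=C(C)/C#C[C@@]1(O)C(C)(C)C[C@H](O[Si](C)(C)C(C)(C)C)C[C@@]1(C)O | intermediate
13 | (1R,2R,4S)-4-(tert-butyldimethylsilyloxy)-1-[(1E,3E)-5-hydroxy-3-methylpenta-1,3-dienyl]-2,6,6-trimethylcyclohexane-1,2-diol | OC/C=C(C)/C=C/[C@@]1(O)C(C)(C)C[C@H](O[Si](C)(C)C(C)(C)C)C[C@@]1(C)O | intermediate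
14 | allyl bromide of 13 | BrC/C=C(C)/C=C/[C@@]1(O)C(C)(C)C[C@H](O[Si](C)(C)C(C)(C)C)C[C@@]1(C)O | intermediate (not isolated)
15 | triol-end C15 triphenylphosphonium bromide | [Br-].c1ccccc1[P+](c1ccccc1)(c1ccccc1)C/C=C(C)/C=C/[C@@]1(O)C(C)(C)C[C@H](O[Si](C)(C)C(C)(C)C)C[C@@]1(C)O | intermediate
16 | (2E,4E,6E)-2,7-dimethylocta-2,4,6-trienedial | O=C/C(C)=C/C=C/C=C(C)/C=O | starting material
17 | C25 aldehyde: (2E,4E,6E,8E,10E,12E)-13-[(1R,2R,4S)-4-(tert-butyldimethylsilyloxy)-1,2-dihydroxy-2,6,6-trimethylcyclohexyl]-2,7,11-trimethyltrideca-2,4,6,8,10,12-hexaenal | O=C/C(C)=C/C=C/C=C(C)/C=C/C=C(C)/C=C/[C@@]1(O)C(C)(C)C[C@H](O[Si](C)(C)C(C)(C)C)C[C@@]1(C)O | intermediate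
18 | (1S,2R,4S)-4-(tert-butyldimethylsilyloxy)-2,6,6-trimethyl-1-[(E)-3-methyl-5-(trimethylsilyloxy)pent-3-en-1-ynyl]-2-(trimethylsilyloxy)cyclohexan-1-ol | C[Si](C)(C)OC/C=C(C)/C#C[C@@]1(O)C(C)(C)C[C@H](O[Si](C)(C)C(C)(C)C)C[C@@]1(C)O[Si](C)(C)C | intermediate
19 | lithium alkoxide of 18 | C[Si](C)(C)OC/C=C(C)/C#C[C@@]1(O[Li])C(C)(C)C[C@H](O[Si](C)(C)C(C)(C)C)C[C@@]1(C)O[Si](C)(C)C | intermediate (not isolated)
20 | tertiary propargylic methyl carbonate of 18 (carbonate oxygen trans to the 5-OSiMe3 group) | C[Si](C)(C)OC/C=C(C)/C#C[C@@]1(OC(=O)OC)C(C)(C)C[C@H](O[Si](C)(C)C(C)(C)C)C[C@@]1(C)O[Si](C)(C)C | intermediate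
21 | 5,11-bis-O-(trimethylsilyl) ether of allene 22 (allene chirality written on the central carbon) | C[Si](C)(C)OC/C=C(C)/C([H])=[C@@]=C1C(C)(C)C[C@H](O[Si](C)(C)C(C)(C)C)C[C@@]1(C)O[Si](C)(C)C | intermediate (not isolated)
22 | (2E)-5-[(2R,4S)-4-(tert-butyldimethylsilyloxy)-2-hydroxy-2,6,6-trimethylcyclohexylidene]-3-methylpenta-2,4-dien-1-ol, allene axis R (allene chirality written on the central carbon) | OC/C=C(C)/C([H])=[C@@]=C1C(C)(C)C[C@H](O[Si](C)(C)C(C)(C)C)C[C@@]1(C)O | intermediate
23 | (2E)-3-[(2S,6S,7aR)-6-(tert-butyldimethylsilyloxy)-4,4,7a-trimethyl-2,4,5,6,7,7a-hexahydro-1-benzofuran-2-yl]but-2-en-1-ol | OC/C=C(C)/[C@@H]1C=C2C(C)(C)C[C@H](O[Si](C)(C)C(C)(C)C)C[C@@]2(C)O1 | intermediate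
24 | allyl bromide of 23 | BrC/C=C(C)/[C@@H]1C=C2C(C)(C)C[C@H](O[Si](C)(C)C(C)(C)C)C[C@@]2(C)O1 | intermediate (not isolated)
25 | furanoid-end C15 triphenylphosphonium bromide | [Br-].c1ccccc1[P+](c1ccccc1)(c1ccccc1)C/C=C(C)/[C@@H]1C=C2C(C)(C)C[C@H](O[Si](C)(C)C(C)(C)C)C[C@@]2(C)O1 | intermediate
26 | 3,3'-bis-O-(tert-butyldimethylsilyl) ether of the target | CC(/C=C/C=C(C)/C=C/[C@@]1(O)C(C)(C)C[C@H](O[Si](C)(C)C(C)(C)C)C[C@@]1(C)O)=C\C=C\C=C(C)\C=C\C=C(/C)[C@@H]1C=C2C(C)(C)C[C@H](O[Si](C)(C)C(C)(C)C)C[C@@]2(C)O1 | intermediate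
27 | (3S,5R,6R,3'S,5'R,8'S)-5',8'-epoxy-5,6,5',8'-tetrahydro-β,β-carotene-3,5,6,3'-tetrol | CC(/C=C/C=C(C)/C=C/[C@@]1(O)C(C)(C)C[C@H](O)C[C@@]1(C)O)=C\C=C\C=C(C)\C=C\C=C(/C)[C@@H]1C=C2C(C)(C)C[C@H](O)C[C@@]2(C)O1 | target

## Step count and risks

Total: 18 steps. Longest linear sequence: 14 steps (steps 1–6, 8 and 12–18).

**Step 8 (key addition).** The hindered ketone may not accept the titanium-bound alkynyl group, or a background anti attack may give the 6-epimer (cis-diol). The fallback sets out from 7 and comes back at 12. Lithium acetylide 10, made from 9 and n-BuLi as in step 8, is quenched with excess Me2SiCl2 to give the alkynylchlorosilane F1, which silylates the tertiary hydroxyl of 7 (imidazole, DMF) to the tethered silyl ether F2. Catalytic Bu4N[Ph3SiF2] in THF turns the silicon into a pentacoordinate silicate that passes the alkynyl group to the neighbouring carbonyl carbon through a five-membered transition state, necessarily on the face of O5. NH4F in MeOH then removes the silicon tether and the O-SiMe3 group to give the trans-diol enynol F3, and Me3SiCl/Et3N (conditions of step 7) silylates its primary hydroxyl again to give 12.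

**Step 14 (SN2' hydrogenolysis).** The hindered carbonate 20 may form poorly in step 13, and its ionisation may erode the allene axis or give the enyne instead of the allene. The fallback sets out from 7 and comes back at 22. It brings in C9 instead of hydride as the anti-SN2' nucleophile, so that the easily made 6-epimeric adduct leads to the same allene.
- Me3SiOTf/2,6-lutidine silylates the tertiary hydroxyl of 7 to the silyloxy ketone F4.
- Ethynylmagnesium bromide in THF adds to F4 on the face opposite to the axial 5-OSiMe3 group and the axial C1 methyl (Felkin–Anh), and ClCO2Me traps the alkoxide as the methyl carbonate F5.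
- Bu4NF frees O5, which closes the cis-fused cyclic carbonate F6 (ethynyl trans to O5).
- The alkenylboronate F7, (Z)-3-(4,4,5,5-tetramethyl-1,3,2-dioxaborolan-2-yl)but-2-en-1-ol, is made from but-2-yn-1-ol with bis(pinacolato)diboron, CuCl/NaOt-Bu and MeOH (syn addition, boron on the carbon remote from oxygen).
- Pd(PPh3)4 in THF couples F6 with F7: zerovalent palladium ionises the carbonate anti, CO2 is lost, the freed alkoxide activates boron and the alkenyl group passes from palladium to C8 with retention. C9 therefore enters anti to the former C6–O bond (palladium-catalysed allene coupling of a propargylic cyclic carbonate with an organoboron reagent) and 22 results directly.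

**Step 17 (final Wittig).** The furanoid ylide can open the dihydrofuran by vinylogous β-elimination, or give poor conversion with the sensitive C25 aldehyde. The fallback sets out from 23 and 17 and comes back at 26; it exchanges the roles of the partners. MnO2 in CH2Cl2 oxidises 23 to the furanoid C15 aldehyde F8. NaBH4 in MeOH reduces 17 to the C25 alcohol F9, which CBr4/PPh3 converts through the C25 allyl bromide F10 into the C25 phosphonium bromide F11. Wittig olefination of F11 with F8 (NaOMe, then thermal isomerisation) gives 26, with no carbanion next to the C8' ether.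

## Further compounds

F1 | step 8 | chlorodimethyl[(E)-3-methyl-5-(trimethylsilyloxy)pent-3-en-1-ynyl]silane | C[Si](C)(Cl)C#C/C(C)=C/CO[Si](C)(C)C
F2 | step 8 | alkynyl(dimethyl)silyl ether of the tertiary hydroxyl of 7 | O=C1C(C)(C)C[C@H](O[Si](C)(C)C(C)(C)C)C[C@@]1(C)O[Si](C)(C)C#C/C(C)=C/CO[Si](C)(C)C
F3 | step 8 | trans-diol enynol (12 without the trimethylsilyl group) | OC/C=C(C)/C#C[C@@]1(O)C(C)(C)C[C@H](O[Si](C)(C)C(C)(C)C)C[C@@]1(C)O
F4 | step 14 | (2R,4S)-4-(tert-butyldimethylsilyloxy)-2,6,6-trimethyl-2-(trimethylsilyloxy)cyclohexan-1-one | O=C1C(C)(C)C[C@H](O[Si](C)(C)C(C)(C)C)C[C@@]1(C)O[Si](C)(C)C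
F5 | step 14 | methyl carbonate of the ethynyl adduct of F4 (ethynyl trans to 5-OSiMe3) | C#C[C@]1(OC(=O)OC)C(C)(C)C[C@H](O[Si](C)(C)C(C)(C)C)C[C@@]1(C)O[Si](C)(C)C
F6 | step 14 | cis-fused 5,6-cyclic carbonate bearing the ethynyl group at C6 (ethynyl trans to the C5 oxygen) | C#C[C@]1(OC(=O)O2)C(C)(C)C[C@H](O[Si](C)(C)C(C)(C)C)C[C@]12C
F7 | step 14 | (Z)-3-(4,4,5,5-tetramethyl-1,3,2-dioxaborolan-2-yl)but-2-en-1-ol | OC/C=C(\C)B1OC(C)(C)C(C)(C)O1
F8 | step 17 | furanoid C15 aldehyde, (2E)-3-[(2S,6S,7aR)-6-(tert-butyldimethylsilyloxy)-4,4,7a-trimethyl-2,4,5,6,7,7a-hexahydro-1-benzofuran-2-yl]but-2-enal | O=C/C=C(C)/[C@@H]1C=C2C(C)(C)C[C@H](O[Si](C)(C)C(C)(C)C)C[C@@]2(C)O1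
F9 | step 17 | C25 alcohol from 17 | OC/C(C)=C/C=C/C=C(C)/C=C/C=C(C)/C=C/[C@@]1(O)C(C)(C)C[C@H](O[Si](C)(C)C(C)(C)C)C[C@@]1(C)O
F10 | step 17 | C25 allyl bromide | BrC/C(C)=C/C=C/C=C(C)/C=C/C=C(C)/C=C/[C@@]1(O)C(C)(C)C[C@H](O[Si](C)(C)C(C)(C)C)C[C@@]1(C)O
F11 | step 17 | C25 triphenylphosphonium bromide | [Br-].c1ccccc1[P+](c1ccccc1)(c1ccccc1)C/C(C)=C/C=C/C=C(C)/C=C/C=C(C)/C=C/[C@@]1(O)C(C)(C)C[C@H](O[Si](C)(C)C(C)(C)C)C[C@@]1(C)O
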